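Assumption: 2',6'-dihydroxy-4'-methoxyacetophenone (compound 20) is treated as a purchasable building block; if it had to be made, methylation of the non-chelated hydroxyl of phloroacetophenone would supply it in one step.

## The problem

The target 24 is a biflavonoid in which C3' of a 5-hydroxy-7-methoxyflavone is bonded to C6 of a 3,7-dihydroxy-4'-methoxyflavonol; ring B of the flavone unit is thus a 1,3,4-trisubstituted anisole. There is no stereocenter, and the biaryl axis has only two ortho substituents (the C4' methoxy and the flavonol C7 hydroxyl) beside two hydrogens, so it rotates freely and nothing stereochemical needs control. The difficulty is regiochemical: three methyl ethers and three free hydroxyls sit at fixed positions, and no late selective demethylation can sort them. Each methoxy must therefore arrive with a building block, and each hydroxyl must be carried as a removable ether or freed by chelation. Two different chromones (a 3-hydroxychromone without a C5 oxygen and a 5-hydroxychromone without a C3 oxygen) must be built on one biaryl in an order where making the second does not destroy the first. The sensitive groups are the chromone rings (opened by hot hydroxide), the enolic 3-hydroxyl of the flavonol (oxidized in basic air), the aryl benzyl ethers (strong Lewis acids) and, on the way, enol ethers (acid). The enabling feature is the pattern of flavone ring B: C4' (OMe) is para to C1', which carries the carboxyl-level carbon C2 of the flavone, and C3' (the flavonol aryl) is the neighbour of C4'. A 2-methoxy-3-arylbuta-1,3-diene and a propiolate give exactly this pattern, with C3'/C4' as the inner diene carbons, C2'/C5' as its termini and C1'/C6' as the alkyne carbons; the aryl-bearing diene carbon can be the acetyl carbon of a resacetophenone that already is flavonol ring A.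

## Retrosynthesis

**24 to 23.** The last cut removes the two O-benzyl groups at the flavonol C3 and C7 oxygens of the target 24, leading back to the dibenzyl ether 23. Benzyl is chosen because hydrogenolysis leaves the three methyl ethers untouched. The forward step only has to spare the chromone double bonds.

**23 to 19 and 20.** Flavone ring C is cut at C2–C3 and O1–C2, leading back through the 1,3-diketone 22 to the benzyl ester 19 and acetophenone 20. This is preferred over an acylation at C4–C4a because the cycloaddition delivers flavone C2 as an ester, and because 20 already carries the ring A pattern (methoxy at the future C7, two equivalent hydroxyls). Whichever hydroxyl closes, the same flavone forms, and the other becomes the 5-hydroxyl. The forward reaction needs a C-acylation of the lithium polyanion 21 that leaves the protected flavonol alone.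

**19 to 13 and 14.** The flavonol is taken apart next: the ester and the 3-O-benzyl group go back to flavonol acid 18. Ring C is cut at O1–C2 and C3–OH (oxidative closure of chalcone acid 16, via dihydroflavonol 17) and at C2–C3 (aldol with aldehyde 14, after saponification of 13 to acid 15). The flavonol is built before the flavone for two reasons. The acetyl group must be consumed before any enolate chemistry is run on the ester, and a finished chromone should not see aqueous alkali and peroxide. The ester will not survive those media, so it is hydrolysed on purpose and re-formed in the same operation that caps the 3-hydroxyl.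

**13 to 11.** The acetyl–aryl bond at the future flavonol C4a is cut, and the benzyl group is restored on the oxygen that becomes O1 (via the acetylated bis-benzyl ether 12). In biaryl ester 11 only one ring carbon is ortho/para to both ether oxygens and unhindered, so an electrophilic acylation has one site. The Lewis acid chelate of the new ketone distinguishes the two benzyl ethers.

**11 to 8 and 9.** The central anisole ring is reduced by two hydrogens to the 1,4-cyclohexadiene 10, which is the [4+2] adduct of diene 8 and methyl propiolate 9. The cut removes C1'–C2' and C5'–C6'. Compared with an aryl–aryl coupling it needs no halogenated or metallated flavonoid precursor and fixes the biaryl position by construction. The forward step must give the para orientation (ester opposite methoxy).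

**8 to 1.** The bond between the two inner diene carbons is cut to enol triflate 4 and the zinc reagent 7, made from methyl vinyl ether 5 through the lithium compound 6. Triflate 4 comes from ketone 2 through its potassium enolate 3, and 2 from 2,4-dihydroxyacetophenone 1. The acetyl carbon of 1 ends as C3' of the target.

## Roads not taken

**Alternative 1:** The cut is the C4a–C5 bond of flavone ring A. The ring is unravelled into a 4-methoxy-2-pyranone that carries a β-diketone chain on the finished biaryl flavonol, the pyranone diketone A1. In the forward step, methoxide would open the lactone of A1 to an enol ether keto ester, and the methylene flanked by two carbonyls would close onto the ester carbon. Aromatization would give the 2,6-dihydroxy-4-methoxyphenyl diketone A2, ready for cyclodehydration.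
- Merits: the oxygen pattern of ring A is written into the pyranone, so no polyphenol has to be handled as a polyanion. The idea is biomimetic.
- Weak points: the open chain has several acidic methylenes and several electrophilic carbonyls, so aldol-type closures onto a ketone can compete with the wanted Claisen closure. A1 would itself be assembled by a strong-base acylation with an ester such as 19, so the step it is meant to avoid returns earlier.
- Comparison: A2 is the same compound as 22, which the chosen route reaches in one operation from 19 and 20. Alternative 1 is equal in what it delivers and would be better only if an acetophenone of type 20 were unavailable or a ring A analogue were wanted. It says nothing about the biaryl bond.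

**Alternative 2:** The cut is O1–C2 and C3–O of flavonol ring C, made last, on the 2'-hydroxychalcone A3 that already carries the complete flavone. Alkaline hydrogen peroxide would convert chalcone A3 into the 7-O-benzyl derivative A4, and A4 is one hydrogenolysis from the target.
- Merits: the 3-hydroxyl is never protected, which saves the benzylation of step 9, and the oxidation-prone flavonol appears only at the end, as A4. In protecting-group economy this road is better than the chosen one.
- Weak points: chalcone formation and the oxidation expose a 5-hydroxyflavone to aqueous alkali and peroxide, which open chromones. The acetyl group for A3 would have to be introduced beside the strongly activated ring A of the flavone, or carried through the flavone-forming condensation where its own enolate competes.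
- Comparison: the chosen plan uses the same oxidative closure (step 8) but earlier, on a substrate with one activated ring and no chromone. It pays one extra step for that compared with the passage from A3 to A4, and the biaryl bond still has to come from elsewhere.

**Alternative 3:** The cut removes three bonds of flavone ring C (C4a–C4, C4–C3 and O1–C2). The pieces are the symmetric 2-iodo-5-methoxyresorcinol A5, carbon monoxide and the terminal alkyne A6 on the biaryl flavonol. Palladium-catalysed carbonylative coupling of A5 with A6, followed in the same flask by 6-endo addition of a phenol to the alkynyl ketone so formed, would give the 3,7-di-O-benzyl derivative A7 of the target. Compound A7 is identical with 23.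
- Merits: this is the most convergent road. It avoids excess strong base near the flavonol, and the symmetry of A5 removes any question of which hydroxyl closes. In mildness toward the flavonol it is better than step 10.
- Weak points: the iodide of A5 is flanked by two free hydroxyls and is very electron-rich, so oxidative addition is slow. Direct coupling without carbon monoxide leads to a benzofuran, and 5-exo closure to an aurone competes with the flavone A7. A6 would need about three extra steps from an ester.
- Comparison: counted from the common ester stage the chosen plan is shorter (one operation from 19 to 23, the same compound as A7) and uses a purchasable partner. It sets a well-established diketone cyclization against the cleaner conditions of the annulation.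

All three alternatives are end-game choices that presuppose the C3'–C6 biaryl. A direct aryl–aryl coupling would make that bond in fewer steps than the cycloaddition. What the chosen plan offers in return is that the position of the biaryl bond is never in doubt and that every carbon comes from simple commercial materials.

Key step: step 4

## Route

Step 1
Reactants: 1 2,4-dihydroxyacetophenone
Product: 2 1-[2,4-bis(benzyloxy)phenyl]ethan-1-one
Conditions: BnBr, K2CO3, KI (cat.), DMF, 80 °C
Reagents that add atoms: benzyl bromide, BrCc1ccccc1
Why: Williamson ether synthesis; DMF and heat are needed because the 2-hydroxyl is hydrogen-bonded to the ketone, and both phenols must be capped before enolate chemistry.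

Step 2
Reactants: 2 1-[2,4-bis(benzyloxy)phenyl]ethan-1-one
Product: 4 1-[2,4-bis(benzyloxy)phenyl]ethenyl trifluoromethanesulfonate, via potassium enolate 3 (not isolated)
Conditions: KN(SiMe3)2 (1.0 equiv), THF, −78 °C; then PhNTf2, −78 → 0 °C
Reagents that add atoms: N-phenylbis(trifluoromethanesulfonimide), O=S(=O)(N(c1ccccc1)S(=O)(=O)C(F)(F)F)C(F)(F)F
Why: Enol triflate formation by kinetic deprotonation of the methyl ketone (only one enolate is possible) and O-sulfonylation; no excess base is used, so the product is not eliminated to the arylalkyne.

Step 3
Reactants: 4 1-[2,4-bis(benzyloxy)phenyl]ethenyl trifluoromethanesulfonate; 5 methyl vinyl ether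
Product: 8 2-[2,4-bis(benzyloxy)phenyl]-3-methoxybuta-1,3-diene, via 1-methoxyvinyllithium 6 (not isolated), via 1-methoxyvinylzinc chloride 7 (not isolated)
Conditions: 5, t-BuLi, THF, −78 → 0 °C; ZnCl2, 0 °C; then 4, Pd(PPh3)4 (5 mol %), THF, 25–45 °C; NaHCO3 work-up, Et3N-deactivated silica
Reagents that add atoms: none
Why: α-Lithiation of the vinyl ether, transmetalation to zinc and Negishi coupling with the alkenyl triflate under zerovalent palladium catalysis; an sp2–sp2 coupling has no β-hydride pathway, and the neutral conditions and buffered work-up preserve the acid-labile 2-methoxydiene.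

Step 4
Reactants: 8 2-[2,4-bis(benzyloxy)phenyl]-3-methoxybuta-1,3-diene; 9 methyl propiolate
Product: 10 methyl 5-[2,4-bis(benzyloxy)phenyl]-4-methoxycyclohexa-1,4-diene-1-carboxylate
Conditions: 9 (3 equiv), BHT (cat.), toluene, 110 °C, sealed tube, base-washed glassware; concentrate and use directly
Reagents that add atoms: none
Why: Thermal normal-demand Diels–Alder reaction in which the HOMO of the 2-methoxydiene and the LUMO of the propiolate combine in a concerted, asynchronous [4+2] cycloaddition; the closest precedent is the para-selective addition of 2-alkoxy- and 2-silyloxybutadienes to propiolates and acrylates. The six-membered ring (the future flavone ring B) closes by intermolecular cycloaddition from the s-cis diene, and both new σ bonds (C1'–C2' and C5'–C6') form in the same step. No stereocenter is created, because the alkyne leaves a 1,4-cyclohexadiene whose ring atoms are only sp2 carbons and CH2 groups. The selectivity needed is para regiochemistry, with the ester carbon opposite the methoxy carbon. The methoxy oxygen raises the HOMO coefficient at its own methylene terminus, which therefore bonds to the β carbon of the propiolate. The competing director, the aryl group on the neighbouring diene carbon, is twisted out of the diene plane by its ortho benzyloxy group and the flanking vinyl unit, so its conjugative influence should be small. Excess dienophile, a radical inhibitor and acid-free glassware are meant to suppress diene dimerization and enol ether hydrolysis.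

Step 5
Reactants: 10 methyl 5-[2,4-bis(benzyloxy)phenyl]-4-methoxycyclohexa-1,4-diene-1-carboxylate
Product: 11 methyl 3-[2,4-bis(benzyloxy)phenyl]-4-methoxybenzoate
Conditions: DDQ (1.1 equiv), toluene, 0 °C → rt
Reagents that add atoms: none
Why: DDQ dehydrogenation of a 1,4-cyclohexadiene: hydride abstraction from the doubly allylic CH2 next to the enol ether gives an oxygen-stabilized cation that loses a proton to the anisole; aryl benzyl ethers and the ester are inert at room temperature.

Step 6
Reactants: 11 methyl 3-[2,4-bis(benzyloxy)phenyl]-4-methoxybenzoate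
Product: 13 methyl 3-[5-acetyl-2-(benzyloxy)-4-hydroxyphenyl]-4-methoxybenzoate, via acetylated bis-benzyl ether 12 (not isolated)
Conditions: AcCl (1.5 equiv), TiCl4 (2.5 equiv), CH2Cl2, −40 → 0 °C; aq. HCl
Reagents that add atoms: acetyl chloride, CC(Cl)=O
Why: Friedel–Crafts acylation at the only unhindered carbon that is ortho/para to both ether oxygens of the resorcinol ring (the ester-bearing anisole ring is deactivated); the TiCl4 chelate of the new ketone then cleaves only the benzyl ether ortho to the carbonyl (chelation-assisted dealkylation), leaving the para ether in place.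

Step 7
Reactants: 13 methyl 3-[5-acetyl-2-(benzyloxy)-4-hydroxyphenyl]-4-methoxybenzoate; 14 4-methoxybenzaldehyde
Product: 16 3-{2-(benzyloxy)-4-hydroxy-5-[(2E)-3-(4-methoxyphenyl)prop-2-enoyl]phenyl}-4-methoxybenzoic acid, via acetophenone acid 15 (not isolated)
Conditions: KOH, EtOH/H2O, 50 °C; then 14, rt; aq. HCl
Reagents that add atoms: potassium hydroxide, [K+].[OH-]
Why: Ester saponification followed by Claisen–Schmidt (crossed aldol) condensation with a non-enolizable aldehyde; E1cB dehydration gives the thermodynamically preferred E chalcone, and hydrolysing the ester on purpose avoids an ester/acid mixture.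

Step 8
Reactants: 16 3-{2-(benzyloxy)-4-hydroxy-5-[(2E)-3-(4-methoxyphenyl)prop-2-enoyl]phenyl}-4-methoxybenzoic acid
Product: 18 3-[7-(benzyloxy)-3-hydroxy-2-(4-methoxyphenyl)-4-oxo-4H-chromen-6-yl]-4-methoxybenzoic acid, via trans-dihydroflavonol 17 (not isolated)
Conditions: NaOH, 30% H2O2, MeOH/THF, 0 °C → rt; aq. HCl
Reagents that add atoms: hydrogen peroxide, OO
Why: Algar–Flynn–Oyamada oxidation: closure of the 2'-phenoxide onto the enone with oxygen transfer from hydroperoxide gives the racemic trans-dihydroflavonol, which is oxidized on to the flavonol; the absence of a 6'-substituent and the p-methoxy B ring favour flavonol over aurone.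

Step 9
Reactants: 18 3-[7-(benzyloxy)-3-hydroxy-2-(4-methoxyphenyl)-4-oxo-4H-chromen-6-yl]-4-methoxybenzoic acid
Product: 19 benzyl 3-[3,7-bis(benzyloxy)-2-(4-methoxyphenyl)-4-oxo-4H-chromen-6-yl]-4-methoxybenzoate
Conditions: BnBr (2.5 equiv), K2CO3, DMF, 60 °C
Reagents that add atoms: benzyl bromide, BrCc1ccccc1
Why: Double O-alkylation (Williamson ether synthesis and carboxylate alkylation) caps the oxidation-prone 3-hydroxyl and turns the acid back into an ester acyl donor in one operation.

Step 10
Reactants: 19 benzyl 3-[3,7-bis(benzyloxy)-2-(4-methoxyphenyl)-4-oxo-4H-chromen-6-yl]-4-methoxybenzoate; 20 2',6'-dihydroxy-4'-methoxyacetophenone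
Product: 23 3,7-di-O-benzyl derivative of the target, via trilithium polyanion 21 (not isolated), via 1,3-diketone 22 (not isolated)
Conditions: 20 (1.5 equiv), LiN(SiMe3)2 (4 equiv per 20), THF, −78 → −10 °C; then 19, −78 °C → rt; aq. HCl; then AcOH, H2SO4 (cat.), 80 °C
Reagents that add atoms: none
Why: Crossed Claisen condensation of the lithium polyanion of an o-hydroxyacetophenone with an aryl ester (C-acylation), then acid-catalysed cyclodehydration of the 1,3-diketone to the chromone; the two phenols of 22 are equivalent, so only one flavone can form and the unused hydroxyl becomes the chelated 5-hydroxyl.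

Step 11
Reactants: 23 3,7-di-O-benzyl derivative of the target
Product: 24 target
Conditions: H2 (1 atm), 10% Pd/C, THF/MeOH, rt
Reagents that add atoms: none
Why: Hydrogenolysis of the two benzyl ethers over palladium on carbon; the methyl ethers and the chromone double bonds should not be touched at 1 atm and room temperature if the reaction is stopped at completion.

## Compound list

1 | 2,4-dihydroxyacetophenone | CC(=O)c1ccc(O)cc1O | starting material
2 | 1-[2,4-bis(benzyloxy)phenyl]ethan-1-one | CC(=O)c1ccc(OCc2ccccc2)cc1OCc1ccccc1 | intermediate
3 | potassium 1-[2,4-bis(benzyloxy)phenyl]ethen-1-olate (enolate of 2, not isolated) | C=C([O-])c1ccc(OCc2ccccc2)cc1OCc1ccccc1.[K+] | intermediate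
4 | 1-[2,4-bis(benzyloxy)phenyl]ethenyl trifluoromethanesulfonate | C=C(OS(=O)(=O)C(F)(F)F)c1ccc(OCc2ccccc2)cc1OCc1ccccc1 | intermediate
5 | methyl vinyl ether (methoxyethene) | C=COC | starting material
6 | 1-methoxyvinyllithium, (1-methoxyethenyl)lithium (not isolated) | [Li]C(=C)OC | intermediate
7 | 1-methoxyvinylzinc chloride, chloro(1-methoxyethenyl)zinc (not isolated) | Cl[Zn]C(=C)OC | intermediate
8 | 2-[2,4-bis(benzyloxy)phenyl]-3-methoxybuta-1,3-diene | C=C(C(=C)OC)c1ccc(OCc2ccccc2)cc1OCc1ccccc1 | intermediate
9 | methyl propiolate (methyl prop-2-ynoate) | C#CC(=O)OC | starting material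
10 | methyl 5-[2,4-bis(benzyloxy)phenyl]-4-methoxycyclohexa-1,4-diene-1-carboxylate | COC(=O)C1=CCC(OC)=C(C1)c1ccc(OCc2ccccc2)cc1OCc1ccccc1 | intermediate
11 | methyl 3-[2,4-bis(benzyloxy)phenyl]-4-methoxybenzoate | COC(=O)c1ccc(OC)c(c1)-c1ccc(OCc2ccccc2)cc1OCc1ccccc1 | intermediate
12 | methyl 3-[5-acetyl-2,4-bis(benzyloxy)phenyl]-4-methoxybenzoate (not isolated) | COC(=O)c1ccc(OC)c(c1)-c1cc(C(C)=O)c(OCc2ccccc2)cc1OCc1ccccc1 | intermediate
13 | methyl 3-[5-acetyl-2-(benzyloxy)-4-hydroxyphenyl]-4-methoxybenzoate | COC(=O)c1ccc(OC)c(c1)-c1cc(C(C)=O)c(O)cc1OCc1ccccc1 | intermediate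
14 | 4-methoxybenzaldehyde | COc1ccc(C=O)cc1 | starting material
15 | 3-[5-acetyl-2-(benzyloxy)-4-hydroxyphenyl]-4-methoxybenzoic acid (present as its dipotassium salt, not isolated) | CC(=O)c1cc(-c2cc(C(=O)O)ccc2OC)c(OCc2ccccc2)cc1O | intermediate
16 | 3-{2-(benzyloxy)-4-hydroxy-5-[(2E)-3-(4-methoxyphenyl)prop-2-enoyl]phenyl}-4-methoxybenzoic acid | COc1ccc(/C=C/C(=O)c2cc(-c3cc(C(=O)O)ccc3OC)c(OCc3ccccc3)cc2O)cc1 | intermediate
17 | racemic trans-3-[7-(benzyloxy)-3-hydroxy-2-(4-methoxyphenyl)-4-oxo-3,4-dihydro-2H-chromen-6-yl]-4-methoxybenzoic acid (2R,3R enantiomer drawn, not isolated) | COc1ccc(cc1)[C@@H]1[C@@H](O)C(=O)c2cc(-c3cc(C(=O)O)ccc3OC)c(OCc3ccccc3)cc2O1 | intermediate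
18 | 3-[7-(benzyloxy)-3-hydroxy-2-(4-methoxyphenyl)-4-oxo-4H-chromen-6-yl]-4-methoxybenzoic acid | COc1ccc(-c2oc3cc(OCc4ccccc4)c(-c4cc(C(=O)O)ccc4OC)cc3c(=O)c2O)cc1 | intermediate
19 | benzyl 3-[3,7-bis(benzyloxy)-2-(4-methoxyphenyl)-4-oxo-4H-chromen-6-yl]-4-methoxybenzoate | COc1ccc(-c2oc3cc(OCc4ccccc4)c(-c4cc(C(=O)OCc5ccccc5)ccc4OC)cc3c(=O)c2OCc2ccccc2)cc1 | intermediate
20 | 2',6'-dihydroxy-4'-methoxyacetophenone, 1-(2,6-dihydroxy-4-methoxyphenyl)ethan-1-one | CC(=O)c1c(O)cc(OC)cc1O | starting material
21 | trilithium 5-methoxy-2-(1-oxidoethenyl)benzene-1,3-diolate (polyanion of 20, not isolated) | [Li+].[Li+].[Li+].C=C([O-])c1c([O-])cc(OC)cc1[O-] | intermediate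
22 | 1-{3-[3,7-bis(benzyloxy)-2-(4-methoxyphenyl)-4-oxo-4H-chromen-6-yl]-4-methoxyphenyl}-3-(2,6-dihydroxy-4-methoxyphenyl)propane-1,3-dione (not isolated) | COc1cc(O)c(C(=O)CC(=O)c2ccc(OC)c(-c3cc4c(=O)c(OCc5ccccc5)c(-c5ccc(OC)cc5)oc4cc3OCc3ccccc3)c2)c(O)c1 | intermediate
23 | 3,7-bis(benzyloxy)-6-[5-(5-hydroxy-7-methoxy-4-oxo-4H-chromen-2-yl)-2-methoxyphenyl]-2-(4-methoxyphenyl)-4H-chromen-4-one | COc1ccc(-c2oc3cc(OCc4ccccc4)c(-c4cc(-c5cc(=O)c6c(O)cc(OC)cc6o5)ccc4OC)cc3c(=O)c2OCc2ccccc2)cc1 | intermediate
24 | 3,7-dihydroxy-6-[5-(5-hydroxy-7-methoxy-4-oxo-4H-chromen-2-yl)-2-methoxyphenyl]-2-(4-methoxyphenyl)-4H-chromen-4-one | COc1ccc(-c2oc3cc(O)c(-c4cc(-c5cc(=O)c6c(O)cc(OC)cc6o5)ccc4OC)cc3c(=O)c2O)cc1 | target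

## Step count and risk

Total: 11 steps. Longest linear sequence: 11 steps (1 to 24); compounds 5, 9, 14 and 20 are bought and enter without separate preparation.

**Step 4 (key step).**
- Risk: incomplete regiocontrol, with the aryl-directed orientation competing with the methoxy-directed one. At the temperature a propiolate needs, the diene may also be lost by dimerization or polymerization, or the enol ether hydrolysed by adventitious acid.
- Fallback: starting from 8, the propiolate is replaced by commercial methyl 2-chloroacrylate, a more reactive and more polarized dienophile that should add at 40–60 °C. It forms the same two bonds in the same orientation and gives racemic methyl 3-[2,4-bis(benzyloxy)phenyl]-1-chloro-4-methoxycyclohex-3-ene-1-carboxylate F1. DBU in toluene then removes hydrogen chloride to give 10 together with its conjugated isomer methyl 3-[2,4-bis(benzyloxy)phenyl]-4-methoxycyclohexa-1,3-diene-1-carboxylate F2. The fallback rejoins the route at 10, and F2 converges on 11 in the DDQ step.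

**Step 6.**
- Risk: transfer of benzyl cations under the Lewis acid (C-benzylation of unreacted, electron-rich 11), loss of both benzyl ethers, or incomplete cleavage of the ortho ether.
- Fallback: starting from 11, both benzyl groups are removed by hydrogenolysis (H2, Pd/C) to give methyl 3-(2,4-dihydroxyphenyl)-4-methoxybenzoate F3. The free resorcinol is C-acetylated with AcOH and BF3·OEt2 at 80 °C (Nencki-type acylation at the same carbon) to methyl 3-(5-acetyl-2,4-dihydroxyphenyl)-4-methoxybenzoate F4. One equivalent of BnBr with K2CO3 in acetone then benzylates only the non-chelated hydroxyl and returns 13.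

**Step 2.**
- Risk: ionization or hydrolysis of the electron-rich α-aryl enol triflate during isolation, or base-induced elimination to the arylalkyne.
- Fallback: starting from 2, the lithium reagent 6 (with CeCl3 if enolization interferes) is added to the ketone to give racemic 2-[2,4-bis(benzyloxy)phenyl]-3-methoxybut-3-en-2-ol F5. Dehydration with the Burgess reagent, for which only the methyl group offers β-hydrogens, returns diene 8 without any triflate or palladium step.

**Step 10.**
- Risk: slow C-acylation by an electron-rich (anisate-type) ester, which leaves the polyanion 21 free to attack the chromone of the flavonol or to be quenched; benzyl migration during the acidic cyclodehydration.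
- Fallback: starting from 19, LiOH saponification gives 3-[3,7-bis(benzyloxy)-2-(4-methoxyphenyl)-4-oxo-4H-chromen-6-yl]-4-methoxybenzoic acid F6. Esterification of one hydroxyl of 20 with EDC·HCl and DMAP gives 2-acetyl-3-hydroxy-5-methoxyphenyl 3-[3,7-bis(benzyloxy)-2-(4-methoxyphenyl)-4-oxo-4H-chromen-6-yl]-4-methoxybenzoate F7. A Baker–Venkataraman O-to-C acyl shift (KOH, pyridine, 50 °C) then delivers the diketone 22, which is cyclized as in step 10 to rejoin the route at 23.

**Step 11.**
- Risk: over-reduction of a chromone C2–C3 double bond, or stalling of the hydrogenolysis through poor solubility and adsorption of the polyphenol on the catalyst.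
- Fallback: starting from 23, the benzyl ethers are cleaved with BCl3 and pentamethylbenzene as cation scavenger in CH2Cl2 at −78 °C, which gives 24 directly. Non-chelated methyl ethers are not expected to be cleaved at that temperature. No new compound is involved.

## Further compounds

F1 | step 4 | methyl 3-[2,4-bis(benzyloxy)phenyl]-1-chloro-4-methoxycyclohex-3-ene-1-carboxylate (racemic) | COC(=O)C1(Cl)CCC(OC)=C(C1)c1ccc(OCc2ccccc2)cc1OCc1ccccc1
F2 | step 4 | methyl 3-[2,4-bis(benzyloxy)phenyl]-4-methoxycyclohexa-1,3-diene-1-carboxylate | COC(=O)C1=CC(c2ccc(OCc3ccccc3)cc2OCc2ccccc2)=C(OC)CC1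
F3 | step 6 | methyl 3-(2,4-dihydroxyphenyl)-4-methoxybenzoate | COC(=O)c1ccc(OC)c(c1)-c1ccc(O)cc1O
F4 | step 6 | methyl 3-(5-acetyl-2,4-dihydroxyphenyl)-4-methoxybenzoate | COC(=O)c1ccc(OC)c(c1)-c1cc(C(C)=O)c(O)cc1O
F5 | step 2 | 2-[2,4-bis(benzyloxy)phenyl]-3-methoxybut-3-en-2-ol (racemic) | C=C(OC)C(C)(O)c1ccc(OCc2ccccc2)cc1OCc1ccccc1
F6 | step 10 | 3-[3,7-bis(benzyloxy)-2-(4-methoxyphenyl)-4-oxo-4H-chromen-6-yl]-4-methoxybenzoic acid | COc1ccc(-c2oc3cc(OCc4ccccc4)c(-c4cc(C(=O)O)ccc4OC)cc3c(=O)c2OCc2ccccc2)cc1
F7 | step 10 | 2-acetyl-3-hydroxy-5-methoxyphenyl 3-[3,7-bis(benzyloxy)-2-(4-methoxyphenyl)-4-oxo-4H-chromen-6-yl]-4-methoxybenzoate | COc1ccc(-c2oc3cc(OCc4ccccc4)c(-c4cc(C(=O)Oc5cc(OC)cc(O)c5C(C)=O)ccc4OC)cc3c(=O)c2OCc2ccccc2)cc1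
F0 | step 11 | none | none
A1 | alternative 1 | 1-{3-[3,7-bis(benzyloxy)-2-(4-methoxyphenyl)-4-oxo-4H-chromen-6-yl]-4-methoxyphenyl}-4-(4-methoxy-2-oxo-2H-pyran-6-yl)butane-1,3-dione | COc1cc(CC(=O)CC(=O)c2ccc(OC)c(-c3cc4c(=O)c(OCc5ccccc5)c(-c5ccc(OC)cc5)oc4cc3OCc3ccccc3)c2)oc(=O)c1
A2 | alternative 1 | 1-{3-[3,7-bis(benzyloxy)-2-(4-methoxyphenyl)-4-oxo-4H-chromen-6-yl]-4-methoxyphenyl}-3-(2,6-dihydroxy-4-methoxyphenyl)propane-1,3-dione | COc1cc(O)c(C(=O)CC(=O)c2ccc(OC)c(-c3cc4c(=O)c(OCc5ccccc5)c(-c5ccc(OC)cc5)oc4cc3OCc3ccccc3)c2)c(O)c1
A3 | alternative 2 | (2E)-1-{4-(benzyloxy)-2-hydroxy-5-[5-(5-hydroxy-7-methoxy-4-oxo-4H-chromen-2-yl)-2-methoxyphenyl]phenyl}-3-(4-methoxyphenyl)prop-2-en-1-one | COc1ccc(/C=C/C(=O)c2cc(-c3cc(-c4cc(=O)c5c(O)cc(OC)cc5o4)ccc3OC)c(OCc3ccccc3)cc2O)cc1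
A4 | alternative 2 | 7-O-benzyl derivative of the target | COc1ccc(-c2oc3cc(OCc4ccccc4)c(-c4cc(-c5cc(=O)c6c(O)cc(OC)cc6o5)ccc4OC)cc3c(=O)c2O)cc1
A5 | alternative 3 | 2-iodo-5-methoxybenzene-1,3-diol | COc1cc(O)c(I)c(O)c1
A6 | alternative 3 | 3,7-bis(benzyloxy)-6-(5-ethynyl-2-methoxyphenyl)-2-(4-methoxyphenyl)-4H-chromen-4-one | C#Cc1ccc(OC)c(c1)-c1cc2c(=O)c(OCc3ccccc3)c(-c3ccc(OC)cc3)oc2cc1OCc1ccccc1
A7 | alternative 3 | 3,7-di-O-benzyl derivative of the target | COc1ccc(-c2oc3cc(OCc4ccccc4)c(-c4cc(-c5cc(=O)c6c(O)cc(OC)cc6o5)ccc4OC)cc3c(=O)c2OCc2ccccc2)cc1
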